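**Retrosynthetic overview**
1. Last bond, ring C3 to pyranone C3: Lewis-acid allylation of 4-hydroxy-6-styrylpyranone 15 by the C1–C2–C3 allyl cation from tertiary alcohol 10. Attack anti to the isopropyl group on C4 gives the trans pair of stereocentres and leaves C1=C2.
2. C1–CH3 bond: CH3Li on (R)-cryptone 8, so the carbocycle is built at the C1-ketone oxidation level.
3. Carbocycle: closed at C4–C5 (isopropyl-bearing carbon to ring methylene) by a chiral-cation-directed 6π electrocyclisation of the trienolate of achiral divinyl ketone 5, two steps from 3-methylbutanal.
4. Enabling feature: in the six-membered carbocycle C4 is γ to C1 through C2=C3 and C5 is β to C1. One carbonyl on C1 therefore makes C4 the donor and C5 the acceptor terminus of a single hexatriene, and the C1–C2–C3 allyl triad later relays functionality to C3.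
5. Ring order: the pyranone ring is bought (in 11) and only extended; the carbocycle is the only ring formed (step 3); the two are joined in step 7.

Key step: step 3

Remark: the carbocycle carbons are called C1 (methyl-bearing), C2, C3 (pyranone-bearing), C4 (isopropyl-bearing), C5 and C6 throughout.
Remark: the sense of induction of the chiral ammonium salt in step 3 cannot be predicted with certainty; of the pseudoenantiomeric cinchonidinium and cinchoninium salts, the one that gives (R)-8 is chosen by trial.
Remark: CH3Li addition in step 4 is assumed to be unselective at C1; the two C1 epimers are carried together as the single compound 10, because both give the same allyl cation in step 7.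

**Step 1**
Reactants: 1 3-methylbutanal; 2 diethyl {2-[methoxy(methyl)amino]-2-oxoethyl}phosphonate
Product: 3 (E)-N-methoxy-N,5-dimethylhex-2-enamide
Conditions: NaH, THF, 0 °C to rt
Reagents that add atoms: diethyl {2-[methoxy(methyl)amino]-2-oxoethyl}phosphonate (compound 2), CCOP(=O)(CC(=O)N(C)OC)OCC
Why: Horner–Wadsworth–Emmons olefination with a stabilised amide phosphonate should give the E alkene as the thermodynamically preferred geometry.

**Step 2**
Reactants: 3 (E)-N-methoxy-N,5-dimethylhex-2-enamide; 4 vinylmagnesium bromide
Product: 5 (E)-7-methylocta-1,4-dien-3-one
Conditions: CH2=CHMgBr (1.3 equiv), THF, −20 to 0 °C; inverse quench into cold aqueous HCl; used at once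
Reagents that add atoms: vinylmagnesium bromide (compound 4), C=C[Mg]Br
Why: Weinreb ketone synthesis should stop cleanly at single addition, and the inverse acidic quench should protonate the released hydroxylamine before it can add to the vinyl ketone.

**Step 3**
Reactants: 5 (E)-7-methylocta-1,4-dien-3-one
Product: 8 (R)-4-isopropylcyclohex-2-en-1-one, via trienolate 6 (not isolated), via cyclohexadienolate 7 (not isolated)
Conditions: O-allyl-N-(9-anthracenylmethyl)cinchonidinium or -cinchoninium bromide (10 mol %, one pseudoenantiomer, of the sense that gives 8), CsOH·H2O (20 mol %), toluene–CH2Cl2, 0.01 M, −40 °C; AcOH quench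
Reagents that add atoms: none
Why: Proposed new method: hydroxide removes the only acidic hydrogen of 5, a γ-hydrogen on C4 (the vinyl arm has none), to give the cross-conjugated trienolate 6, a 3-oxidohexatriene whose termini C4 and C5 are joined by thermal disrotatory 6π electrocyclisation to cyclohexadienolate 7, and protonation at C6 gives enone 8. The closest known reaction types are the base-mediated cyclisation of phorone to isophorone (the same trienolate ring closure, racemic) and the cation-directed 6π electrocyclisation of azapentadienyl anions under cinchona-derived phase-transfer catalysts (an enantioselective anionic electrocyclisation in a chiral ion pair). The six-membered carbocycle closes in this single C4–C5 bond-forming event, which can equally be read as a 6-endo vinylogous Michael addition. The new stereocentre C4 is fixed by the sense of disrotation, which the chiral ammonium cation of the contact ion pair is meant to bias, while the E geometry of the terminal C3=C4 double bond of 6 keeps the isopropyl group on the outside of the closing termini. The step needs γ over α reactivity and intra- over intermolecular addition: only C4 can reach C5 through a six-membered transition state, since α attack would give a four-membered ring, and high dilution should suppress Michael addition to the vinyl ketone of a second molecule. Low temperature and substoichiometric base are chosen so that 8 is not deprotonated at C4, which would racemise it.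

**Step 4**
Reactants: 8 (R)-4-isopropylcyclohex-2-en-1-one; 9 methyllithium
Product: 10 (4R)-4-isopropyl-1-methylcyclohex-2-en-1-ol (mixture of the two C1 epimers)
Conditions: CH3Li, Et2O, −78 °C; then H2O
Reagents that add atoms: methyllithium (compound 9), [Li]C
Why: 1,2-addition of a hard organolithium to the enone carbonyl at low temperature should give the tertiary allylic alcohol without touching C4; the new C1 centre is expected to form unselectively and the epimers are not separated, which is harmless because C1 becomes planar on ionisation in step 7.

**Step 5**
Reactants: 11 4-hydroxy-6-methyl-2H-pyran-2-one; 12 benzaldehyde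
Product: 14 4-hydroxy-6-(2-hydroxy-2-phenylethyl)-2H-pyran-2-one, via dilithium dianion 13 (not isolated)
Conditions: LiN(i-Pr)2 (2.3 equiv), THF, −78 °C; then 12; aqueous HCl work-up
Reagents that add atoms: none
Why: aldol addition of a dianion, in which the second deprotonation occurs at the vinylogous 6-methyl group and this more reactive carbanion of 13 should add to the aldehyde; the carbinol centre is racemic and is removed in step 6.

**Step 6**
Reactants: 14 4-hydroxy-6-(2-hydroxy-2-phenylethyl)-2H-pyran-2-one
Product: 15 4-hydroxy-6-[(E)-2-phenylethenyl]-2H-pyran-2-one
Conditions: p-toluenesulfonic acid monohydrate (cat.), toluene, reflux, Dean–Stark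
Reagents that add atoms: none
Why: acid-catalysed dehydration of the benzylic β-hydroxy group should give the conjugated styryl unit with E geometry as the thermodynamic product.

**Step 7**
Reactants: 10 (4R)-4-isopropyl-1-methylcyclohex-2-en-1-ol (mixture of the two C1 epimers); 15 4-hydroxy-6-[(E)-2-phenylethenyl]-2H-pyran-2-one
Product: 17 4-hydroxy-3-[(1R,6R)-3-methyl-6-(propan-2-yl)cyclohex-2-en-1-yl]-6-[(E)-2-phenylethenyl]-2H-pyran-2-one, via allyl cation 16 (not isolated)
Conditions: BF3·OEt2 (0.3 equiv), CH2Cl2–CH3NO2, −10 °C, 15 in slight excess
Reagents that add atoms: none
Why: Friedel–Crafts-type allylic alkylation of the kind used to join menthadienol to resorcinols in cannabidiol-type syntheses: both C1 epimers of 10 ionise with loss of water to the same allyl cation 16, and the nucleophilic C3 of the hydroxypyranone should attack its secondary terminus (ring C3) from the face opposite the neighbouring isopropyl group, which sets the trans relationship and places the double bond at C1=C2.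

**Compound list**
1 | 3-methylbutanal | CC(C)CC=O | starting material
2 | diethyl {2-[methoxy(methyl)amino]-2-oxoethyl}phosphonate | CCOP(=O)(CC(=O)N(C)OC)OCC | starting material
3 | (E)-N-methoxy-N,5-dimethylhex-2-enamide | CC(C)C/C=C/C(=O)N(C)OC | intermediate
4 | vinylmagnesium bromide | C=C[Mg]Br | starting material
5 | (E)-7-methylocta-1,4-dien-3-one | C=CC(=O)/C=C/CC(C)C | intermediate
6 | (3E,5E)-7-methylocta-1,3,5-trien-3-olate (trienolate, ion-paired with the ammonium cation) | [O-]/C(C=C)=C/C=C/C(C)C | intermediate (not isolated)
7 | (R)-4-isopropylcyclohexa-1,5-dien-1-olate (cyclohexadienolate) | [O-]C1=CC[C@H](C(C)C)C=C1 | intermediate (not isolated)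
8 | (R)-4-isopropylcyclohex-2-en-1-one ((R)-cryptone) | O=C1C=C[C@@H](C(C)C)CC1 | intermediate
9 | methyllithium | [Li]C | starting material
10 | (4R)-4-isopropyl-1-methylcyclohex-2-en-1-ol (mixture of the two C1 epimers, C4 defined) | CC1(O)C=C[C@@H](C(C)C)CC1 | intermediate
11 | 4-hydroxy-6-methyl-2H-pyran-2-one | CC1=CC(O)=CC(=O)O1 | starting material
12 | benzaldehyde | O=Cc1ccccc1 | starting material
13 | dilithium dianion of 11 (4-oxido, 6-methylide) | [Li+].[Li+].[CH2-]C1=CC([O-])=CC(=O)O1 | intermediate (not isolated)
14 | 4-hydroxy-6-(2-hydroxy-2-phenylethyl)-2H-pyran-2-one (racemic) | OC(CC1=CC(O)=CC(=O)O1)c1ccccc1 | intermediate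
15 | 4-hydroxy-6-[(E)-2-phenylethenyl]-2H-pyran-2-one | O=c1cc(O)cc(/C=C/c2ccccc2)o1 | intermediate
16 | (R)-4-isopropyl-1-methylcyclohex-2-en-1-ylium (allyl cation, charge shared by C1 and C3) | C[C+]1C=C[C@@H](C(C)C)CC1 | intermediate (not isolated)
17 | 4-hydroxy-3-[(1R,6R)-3-methyl-6-(propan-2-yl)cyclohex-2-en-1-yl]-6-[(E)-2-phenylethenyl]-2H-pyran-2-one | CC1=C[C@H](c2c(O)cc(/C=C/c3ccccc3)oc2=O)[C@@H](C(C)C)CC1 | target

**Step count and risks**
Total steps: 7. Longest linear sequence: 5 steps (1, 2, 3, 4, 7).

Most likely to fail:

1. Step 3 (the step carrying the new-method label). The chiral cation may bias the sense of ring closure too weakly, intermolecular Michael oligomerisation may compete, or the product may racemise through γ-deprotonation. Fallback with known chemistry, setting out from 1 and returning at 8: enamine-catalysed Michael addition of 1 to but-3-en-2-one with (R)-α,α-diphenylprolinol trimethylsilyl ether, the enantiomer the usual shielding model predicts for the R aldehyde, should give (R)-2-isopropyl-5-oxohexanal F1. Intramolecular aldol condensation of F1 with LiOH in i-PrOH should then give 8, the ring being closed in that case by the condensation.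

2. Step 7. The acid may add the 4-hydroxyl across the C1=C2 double bond of the product, and configuration may erode through proton loss from the allyl cation to an achiral diene. Fallback, setting out from 10 and returning at 17: BF3·OEt2-catalysed allylation of methyl acetoacetate, which has no hydroxyl that can cyclise, should give methyl 2-[(1R,6R)-6-isopropyl-3-methylcyclohex-2-en-1-yl]-3-oxobutanoate F2. Its dianion (LiN(i-Pr)2, 2.2 equiv, THF, −78 °C) would be acylated at the terminal methyl with N-methoxy-N-methylcinnamamide to give methyl (6E)-2-[(1R,6R)-6-isopropyl-3-methylcyclohex-2-en-1-yl]-3,5-dioxo-7-phenylhept-6-enoate F3. DBU in refluxing toluene should then lactonise F3 to 17, so the pyranone ring is built after the C–C bond.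

3. Step 2. The liberated hydroxylamine may add in conjugate fashion to the divinyl ketone, which may also polymerise during quench and isolation. Fallback, setting out from 1 and returning at 5: Wittig olefination of 1 with (triphenylphosphoranylidene)acetaldehyde should give (E)-5-methylhex-2-enal F4. Addition of CH2=CHMgBr would give (E)-7-methylocta-1,4-dien-3-ol F5, and allylic oxidation with MnO2 in CH2Cl2 would generate 5 under neutral conditions for direct use.

**Further compounds**
F1 | step 3 | (R)-2-isopropyl-5-oxohexanal | O=C[C@@H](C(C)C)CCC(C)=O
F2 | step 7 | methyl 2-[(1R,6R)-6-isopropyl-3-methylcyclohex-2-en-1-yl]-3-oxobutanoate (both epimers at the butanoate C2) | CC1=C[C@H](C(C(C)=O)C(=O)OC)[C@@H](C(C)C)CC1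
F3 | step 7 | methyl (6E)-2-[(1R,6R)-6-isopropyl-3-methylcyclohex-2-en-1-yl]-3,5-dioxo-7-phenylhept-6-enoate | CC1=C[C@H](C(C(=O)OC)C(=O)CC(=O)/C=C/c2ccccc2)[C@@H](C(C)C)CC1
F4 | step 2 | (E)-5-methylhex-2-enal | CC(C)C/C=C/C=O
F5 | step 2 | (E)-7-methylocta-1,4-dien-3-ol (racemic) | C=CC(O)/C=C/CC(C)C
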